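**Retrosynthetic overview**
1. Target 24 ⇐ late arene oxygenation (cleavage of the peri methyl ether, para-oxidation to the quinone, reduction) ⇐ seco acid 21.
2. 21 ⇐ Baeyer–Villiger ring expansion (6→7) of the gem-dimethyl ring-A ketone of tricyclic diketone 18, with opening of the tert-alkyl lactone to CO2H + isopropenyl; the trans ring fusion of 18 carries both stereocentres.
3. 18 ⇐ Friedel–Crafts closure of ring B ⇐ keto ester 16 ⇐ conjugate addition of an acetate unit anti to the aryl group of enone 12, then C-methylation.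
4. 12 ⇐ enantioselective Robinson annulation of 2-arylpropanal 9 with ethyl vinyl ketone (sets the quaternary centre) ⇐ aryl bromide 7 + propanal ⇐ resorcinol + acetone.
5. Ring order: arene → ring A (annulation) → ring B (acylation) → ring A expanded to the lactone and opened.

Assumption: the sense of induction of the organocatalyst in step 5 is taken by analogy; the catalyst enantiomer that gives (S)-12 is the one used.

**Step 1**
Reactants: 1 resorcinol
Product: 2 1,3-dimethoxybenzene
Conditions: MeI, K2CO3, DMF, rt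
Reagents that add atoms: iodomethane CI
Why: Williamson O-methylation of both phenols; one methyl stays in the target and the other is removed in step 10.

**Step 2**
Reactants: 2 1,3-dimethoxybenzene; 3 acetone
Product: 5 1,3-dimethoxy-2-(propan-2-yl)benzene, via carbinol 4 (not isolated)
Conditions: n-BuLi, THF, 0 °C → rt; 3, −78 °C → rt; then Et3SiH, CF3CO2H, CH2Cl2, 0 °C
Reagents that add atoms: none
Why: Directed ortho-lithiation between the two methoxy groups, carbonyl addition, then ionic hydrogenation of the doubly ortho-oxygen-stabilised tertiary benzylic cation.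

**Step 3**
Reactants: 5 1,3-dimethoxy-2-(propan-2-yl)benzene
Product: 7 5-bromo-1,3-dimethoxy-2-(propan-2-yl)benzene, via arylboronate 6 (not isolated)
Conditions: [Ir(OMe)(cod)]2 (1.5 mol%), dtbpy (3 mol%), B2pin2, THF, 80 °C; then CuBr2, MeOH/H2O, 80 °C
Reagents that add atoms: bis(pinacolato)diboron CC1(C)OB(OC1(C)C)B1OC(C)(C)C(C)(C)O1 (boryl group of 6); copper(II) bromide [Cu+2].[Br-].[Br-] (bromine of 7)
Why: Sterically controlled Ir-catalysed C–H borylation takes the only C–H with no ortho substituent (meta to both OMe, which electrophilic bromination cannot reach), and Cu(II) bromodeboronation then gives the bromide.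

**Step 4**
Reactants: 7 5-bromo-1,3-dimethoxy-2-(propan-2-yl)benzene; 8 propanal
Product: 9 rac-2-[3,5-dimethoxy-4-(propan-2-yl)phenyl]propanal
Conditions: [Pd(allyl)Cl]2 (1 mol%), dppf (2 mol%), Cs2CO3, 8 (2 equiv), dioxane, 80 °C
Reagents that add atoms: none
Why: Pd-catalysed α-arylation of an aldehyde enolate with an unhindered aryl bromide; the new centre is racemic and is erased in step 5.

**Step 5**
Reactants: 9 rac-2-[3,5-dimethoxy-4-(propan-2-yl)phenyl]propanal; 10 pent-1-en-3-one
Product: 12 (4S)-4-[3,5-dimethoxy-4-(propan-2-yl)phenyl]-2,4-dimethylcyclohex-2-en-1-one, via keto aldehyde 11 (not isolated)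
Conditions: N-(4-dodecylphenylsulfonyl)prolinamide (20 mol%), 4 Å MS, ClCH2CH2Cl, rt; then p-TsOH (10 mol%), PhMe, 60 °C
Reagents that add atoms: none
Why: Organocatalytic asymmetric Robinson annulation: the enamine of the α-branched aldehyde undergoes Michael addition to the vinyl ketone inside the hydrogen-bonding sulfonamide pocket, which sets the quaternary stereocentre (R in 11, S in 12), and the ethyl ketone then closes ring A by aldol condensation.

**Step 6**
Reactants: 13 tert-butyl acetate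
Product: 14 [(1-tert-butoxyethenyl)oxy]trimethylsilane
Conditions: LDA, THF, −78 °C; Me3SiCl; distil
Reagents that add atoms: chlorotrimethylsilane C[Si](C)(C)Cl
Why: Kinetic ester enolate formation and O-silylation give the silyl ketene acetal used as the two-carbon nucleophile.

**Step 7**
Reactants: 12 (4S)-4-[3,5-dimethoxy-4-(propan-2-yl)phenyl]-2,4-dimethylcyclohex-2-en-1-one; 14 [(1-tert-butoxyethenyl)oxy]trimethylsilane
Product: 16 tert-butyl 2-[(1R,6S)-6-[3,5-dimethoxy-4-(propan-2-yl)phenyl]-2,2,6-trimethyl-3-oxocyclohexyl]acetate, via silyl enol ether 15 (not isolated)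
Conditions: Tf2NH (3 mol%), CH2Cl2, −78 °C; then BnMe3N+F−, MeI, 4 Å MS, THF, −20 °C → rt
Reagents that add atoms: iodomethane CI
Why: Mukaiyama–Michael addition to the silyl-activated enone occurs on the face opposite the pseudo-axial aryl group of the neighbouring quaternary carbon, which sets the second stereocentre trans to aryl; fluoride then unmasks the regiodefined enolate, which is C-methylated to the gem-dimethyl ketone.

**Step 8**
Reactants: 16 tert-butyl 2-[(1R,6S)-6-[3,5-dimethoxy-4-(propan-2-yl)phenyl]-2,2,6-trimethyl-3-oxocyclohexyl]acetate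
Product: 18 (4aS,10aR)-6,8-dimethoxy-1,1,4a-trimethyl-7-(propan-2-yl)-1,3,4,4a,10,10a-hexahydrophenanthrene-2,9-dione, via keto acid 17 (not isolated)
Conditions: CF3CO2H, CH2Cl2, rt; then (CF3CO)2O, 0 °C → rt
Reagents that add atoms: none
Why: Acidolysis of the tert-butyl ester, then intramolecular Friedel–Crafts acylation through the mixed anhydride at the position ortho and para to the two methoxy groups (the two ortho positions are equivalent); the trans-diequatorial aryl and CH2CO groups give the trans-fused ring B without touching either stereocentre.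

**Step 9**
Reactants: 18 (4aS,10aR)-6,8-dimethoxy-1,1,4a-trimethyl-7-(propan-2-yl)-1,3,4,4a,10,10a-hexahydrophenanthrene-2,9-dione
Product: 21 3-[(1S,2S)-5,7-dimethoxy-1-methyl-4-oxo-6-(propan-2-yl)-2-(prop-1-en-2-yl)-1,2,3,4-tetrahydronaphthalen-1-yl]propanoic acid, via lactone 19 (not isolated), via silyl ester 20 (not isolated)
Conditions: Me3SiOOSiMe3 (2 equiv), TMSOTf (10 mol%), CH2Cl2, −40 → 0 °C; then 2,6-lutidine (4 equiv), TMSOTf (3 equiv), 0 °C → rt; aq. NaHCO3, then pH 3
Reagents that add atoms: bis(trimethylsilyl) peroxide C[Si](C)(C)OO[Si](C)(C)C (ring oxygen of 19); trimethylsilyl trifluoromethanesulfonate C[Si](C)(C)OS(=O)(=O)C(F)(F)F (silyl group of 20)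
Why: Proposed new method: a one-flask, silyl-triflate-relayed Baeyer–Villiger ring expansion with eliminative ring opening, in which the TMSOTf-activated dialkyl ketone adds the silyl peroxide and the quaternary CMe2 carbon migrates to oxygen (Criegee 1,2-shift, 6→7) to give ε-lactone 19, after which stoichiometric TMSOTf silylates the lactone carbonyl, the tert-alkyl C–O bond ionises and the hindered pyridine removes a methyl proton kinetically to give the isopropenyl silyl ester 20 (hydrolysed on work-up), with the conjugated, peri-hindered aryl ketone, the arene and both stereocentres spectators; the closest known reactions are the silyl peroxide/TMSOTf Baeyer–Villiger oxidation and the TMSOTf/2,6-lutidine cleavage of tert-butyl esters to silyl esters plus alkene.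

**Step 10**
Reactants: 21 3-[(1S,2S)-5,7-dimethoxy-1-methyl-4-oxo-6-(propan-2-yl)-2-(prop-1-en-2-yl)-1,2,3,4-tetrahydronaphthalen-1-yl]propanoic acid
Product: 22 3-[(1S,2S)-5-hydroxy-7-methoxy-1-methyl-4-oxo-6-(propan-2-yl)-2-(prop-1-en-2-yl)-1,2,3,4-tetrahydronaphthalen-1-yl]propanoic acid
Conditions: BCl3 (3 equiv), CH2Cl2, −78 → −20 °C; MeOH, aq. NaHCO3, then pH 3
Reagents that add atoms: none
Why: Chelation-controlled Lewis-acid ether cleavage: BCl3 bridges the ketone and the peri methoxy group and cleaves only that methyl ether, while the non-chelated methoxy group and the alkene survive at low temperature.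

**Step 11**
Reactants: 22 3-[(1S,2S)-5-hydroxy-7-methoxy-1-methyl-4-oxo-6-(propan-2-yl)-2-(prop-1-en-2-yl)-1,2,3,4-tetrahydronaphthalen-1-yl]propanoic acid
Product: 24 3-[(1S,2S)-5,8-dihydroxy-7-methoxy-1-methyl-4-oxo-6-(propan-2-yl)-2-(prop-1-en-2-yl)-1,2,3,4-tetrahydronaphthalen-1-yl]propanoic acid, via quinone 23 (not isolated)
Conditions: (KSO3)2NO, KH2PO4, acetone/H2O, 0 °C → rt; then Na2S2O4, H2O/EtOAc, rt
Reagents that add atoms: potassium nitrosodisulfonate [K+].[K+].[O]N(S(=O)(=O)[O-])S(=O)(=O)[O-]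
Why: Teuber oxidation: Fremy's radical oxidises the phenol and delivers oxygen to the free para position to give the p-quinone, which dithionite reduces to the hydroquinone; alkene, acid and stereocentres are inert.

**Compound list**
1 | resorcinol | Oc1cccc(O)c1 | starting material
2 | 1,3-dimethoxybenzene | COc1cccc(OC)c1 | intermediate
3 | acetone | CC(C)=O | starting material
4 | 2-(2,6-dimethoxyphenyl)propan-2-ol | COc1cccc(OC)c1C(C)(C)O | intermediate
5 | 1,3-dimethoxy-2-(propan-2-yl)benzene | COc1cccc(OC)c1C(C)C | intermediate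
6 | 2-[3,5-dimethoxy-4-(propan-2-yl)phenyl]-4,4,5,5-tetramethyl-1,3,2-dioxaborolane | COc1cc(B2OC(C)(C)C(C)(C)O2)cc(OC)c1C(C)C | intermediate
7 | 5-bromo-1,3-dimethoxy-2-(propan-2-yl)benzene | COc1cc(Br)cc(OC)c1C(C)C | intermediate
8 | propanal | CCC=O | starting material
9 | rac-2-[3,5-dimethoxy-4-(propan-2-yl)phenyl]propanal | CC(C=O)c1cc(OC)c(C(C)C)c(OC)c1 | intermediate
10 | pent-1-en-3-one (ethyl vinyl ketone) | CCC(=O)C=C | starting material
11 | (2R)-2-[3,5-dimethoxy-4-(propan-2-yl)phenyl]-2-methyl-5-oxoheptanal | O=C[C@@](C)(c1cc(OC)c(C(C)C)c(OC)c1)CCC(=O)CC | intermediate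
12 | (4S)-4-[3,5-dimethoxy-4-(propan-2-yl)phenyl]-2,4-dimethylcyclohex-2-en-1-one | CC1=C[C@@](C)(c2cc(OC)c(C(C)C)c(OC)c2)CCC1=O | intermediate
13 | tert-butyl acetate | CC(=O)OC(C)(C)C | starting material
14 | [(1-tert-butoxyethenyl)oxy]trimethylsilane | C=C(O[Si](C)(C)C)OC(C)(C)C | intermediate
15 | tert-butyl 2-[(1R,6S)-6-[3,5-dimethoxy-4-(propan-2-yl)phenyl]-2,6-dimethyl-3-[(trimethylsilyl)oxy]cyclohex-2-en-1-yl]acetate | CC1=C(O[Si](C)(C)C)CC[C@](C)(c2cc(OC)c(C(C)C)c(OC)c2)[C@H]1CC(=O)OC(C)(C)C | intermediate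
16 | tert-butyl 2-[(1R,6S)-6-[3,5-dimethoxy-4-(propan-2-yl)phenyl]-2,2,6-trimethyl-3-oxocyclohexyl]acetate | CC1(C)[C@H](CC(=O)OC(C)(C)C)[C@@](C)(c2cc(OC)c(C(C)C)c(OC)c2)CCC1=O | intermediate
17 | 2-[(1R,6S)-6-[3,5-dimethoxy-4-(propan-2-yl)phenyl]-2,2,6-trimethyl-3-oxocyclohexyl]acetic acid | CC1(C)[C@H](CC(=O)O)[C@@](C)(c2cc(OC)c(C(C)C)c(OC)c2)CCC1=O | intermediate
18 | (4aS,10aR)-6,8-dimethoxy-1,1,4a-trimethyl-7-(propan-2-yl)-1,3,4,4a,10,10a-hexahydrophenanthrene-2,9-dione (trans-fused) | CC1(C)[C@@H]2CC(=O)c3c(OC)c(C(C)C)c(OC)cc3[C@@]2(C)CCC1=O | intermediate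
19 | (5R,10S)-12,14-dimethoxy-4-oxa-A-homoabieta-8,11,13-triene-3,7-dione (ε-lactone of 18, oxygen between C=O and CMe2) | CC1(C)[C@@H]2CC(=O)c3c(OC)c(C(C)C)c(OC)cc3[C@@]2(C)CCC(=O)O1 | intermediate
20 | trimethylsilyl 3-[(1S,2S)-5,7-dimethoxy-1-methyl-4-oxo-6-(propan-2-yl)-2-(prop-1-en-2-yl)-1,2,3,4-tetrahydronaphthalen-1-yl]propanoate | C=C(C)[C@@H]1CC(=O)c2c(OC)c(C(C)C)c(OC)cc2[C@@]1(C)CCC(=O)O[Si](C)(C)C | intermediate
21 | 3-[(1S,2S)-5,7-dimethoxy-1-methyl-4-oxo-6-(propan-2-yl)-2-(prop-1-en-2-yl)-1,2,3,4-tetrahydronaphthalen-1-yl]propanoic acid | C=C(C)[C@@H]1CC(=O)c2c(OC)c(C(C)C)c(OC)cc2[C@@]1(C)CCC(=O)O | intermediate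
22 | 3-[(1S,2S)-5-hydroxy-7-methoxy-1-methyl-4-oxo-6-(propan-2-yl)-2-(prop-1-en-2-yl)-1,2,3,4-tetrahydronaphthalen-1-yl]propanoic acid | C=C(C)[C@@H]1CC(=O)c2c(O)c(C(C)C)c(OC)cc2[C@@]1(C)CCC(=O)O | intermediate
23 | 3-[(1S,2S)-7-methoxy-1-methyl-4,5,8-trioxo-6-(propan-2-yl)-2-(prop-1-en-2-yl)-1,2,3,4,5,8-hexahydronaphthalen-1-yl]propanoic acid | C=C(C)[C@@H]1CC(=O)C2=C(C(=O)C(OC)=C(C(C)C)C2=O)[C@@]1(C)CCC(=O)O | intermediate
24 | 3-[(1S,2S)-5,8-dihydroxy-7-methoxy-1-methyl-4-oxo-6-(propan-2-yl)-2-(prop-1-en-2-yl)-1,2,3,4-tetrahydronaphthalen-1-yl]propanoic acid (CNP0249049.1) | C=C(C)[C@@H]1CC(=O)c2c(O)c(C(C)C)c(OC)c(O)c2[C@@]1(C)CCC(=O)O | target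

**Step count and risks**
Total step count: 11. Longest linear sequence: 10 (steps 1–5 and 7–11; step 6 is a one-step side branch).

The three steps most likely to fail are 9, 7 and 5.

Step 9 is the proposed new transformation. Its risks are a slow Baeyer–Villiger reaction at the neopentyl ketone under silyl peroxide, arene oxidation, and loss of the ring proton instead of a methyl proton in the opening (which would give the tetrasubstituted alkene and destroy a stereocentre). The fallback uses known chemistry and avoids a free carbocation. It sets out from 18 with a classical peracid Baeyer–Villiger oxidation (mCPBA, NaHCO3, CH2Cl2) and isolation of lactone 19. Methanolysis (NaOMe, MeOH) gives the hydroxy ester methyl 3-[(1S,2R)-2-(2-hydroxypropan-2-yl)-5,7-dimethoxy-1-methyl-4-oxo-6-(propan-2-yl)-1,2,3,4-tetrahydronaphthalen-1-yl]propanoate F1. Syn-dehydration with Burgess reagent (PhMe, 70 °C) gives the isopropenyl ester methyl 3-[(1S,2S)-5,7-dimethoxy-1-methyl-4-oxo-6-(propan-2-yl)-2-(prop-1-en-2-yl)-1,2,3,4-tetrahydronaphthalen-1-yl]propanoate F2. Hydrolysis (LiOH, THF/H2O) comes back to the route at 21.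

Step 7 is risky because the β-carbon of 12 lies next to a quaternary centre: the silyl ketene acetal may add slowly or 1,2, and the fluoride-mediated quaternising methylation may give O-alkylation or proton transfer. The fallback sets out from 12 and replaces the ester nucleophile by a small vinyl group that is oxidised afterwards. Copper-catalysed conjugate addition (vinylmagnesium bromide, CuI, Me3SiCl, THF, −78 °C) gives the silyl enol ether {[(3R,4S)-4-[3,5-dimethoxy-4-(propan-2-yl)phenyl]-3-ethenyl-2,4-dimethylcyclohex-1-en-1-yl]oxy}trimethylsilane F3. MeLi then MeI gives the vinyl ketone (3R,4S)-4-[3,5-dimethoxy-4-(propan-2-yl)phenyl]-3-ethenyl-2,2,4-trimethylcyclohexan-1-one F4. Hydroboration–oxidation (9-BBN; NaOH, H2O2) gives the alcohol (3R,4S)-4-[3,5-dimethoxy-4-(propan-2-yl)phenyl]-3-(2-hydroxyethyl)-2,2,4-trimethylcyclohexan-1-one F5. Jones oxidation gives keto acid 17, where the fallback comes back to the route; 17 is cyclised with trifluoroacetic anhydride as in step 8.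

Step 5 may give low conversion or modest ee with this α-aryl aldehyde and ethyl vinyl ketone. The fallback sets out from 9 and 10 and replaces asymmetric catalysis by resolution. An achiral annulation (pyrrolidine, AcOH, PhMe; then KOH, EtOH) gives rac-4-[3,5-dimethoxy-4-(propan-2-yl)phenyl]-2,4-dimethylcyclohex-2-en-1-one F6. Preparative chiral SFC then separates the enantiomers, and the (S)-enantiomer comes back to the route at 12.

**Further compounds**
F1 | step 9 | methyl 3-[(1S,2R)-2-(2-hydroxypropan-2-yl)-5,7-dimethoxy-1-methyl-4-oxo-6-(propan-2-yl)-1,2,3,4-tetrahydronaphthalen-1-yl]propanoate | CC(C)(O)[C@@H]1CC(=O)c2c(OC)c(C(C)C)c(OC)cc2[C@@]1(C)CCC(=O)OC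
F2 | step 9 | methyl 3-[(1S,2S)-5,7-dimethoxy-1-methyl-4-oxo-6-(propan-2-yl)-2-(prop-1-en-2-yl)-1,2,3,4-tetrahydronaphthalen-1-yl]propanoate | C=C(C)[C@@H]1CC(=O)c2c(OC)c(C(C)C)c(OC)cc2[C@@]1(C)CCC(=O)OC
F3 | step 7 | {[(3R,4S)-4-[3,5-dimethoxy-4-(propan-2-yl)phenyl]-3-ethenyl-2,4-dimethylcyclohex-1-en-1-yl]oxy}trimethylsilane | CC1=C(O[Si](C)(C)C)CC[C@](C)(c2cc(OC)c(C(C)C)c(OC)c2)[C@H]1C=C
F4 | step 7 | (3R,4S)-4-[3,5-dimethoxy-4-(propan-2-yl)phenyl]-3-ethenyl-2,2,4-trimethylcyclohexan-1-one | CC1(C)[C@H](C=C)[C@@](C)(c2cc(OC)c(C(C)C)c(OC)c2)CCC1=O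
F5 | step 7 | (3R,4S)-4-[3,5-dimethoxy-4-(propan-2-yl)phenyl]-3-(2-hydroxyethyl)-2,2,4-trimethylcyclohexan-1-one | CC1(C)[C@H](CCO)[C@@](C)(c2cc(OC)c(C(C)C)c(OC)c2)CCC1=O
F6 | step 5 | rac-4-[3,5-dimethoxy-4-(propan-2-yl)phenyl]-2,4-dimethylcyclohex-2-en-1-one | CC1=CC(C)(c2cc(OC)c(C(C)C)c(OC)c2)CCC1=O
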